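**Retrosynthetic overview**
1. C–D bridge (key step): cut the bond between ring D and its CH2. Ring D is unprotected 1,4-benzoquinone. It traps the 2-arylethyl radical released from a B-alkylcatecholborane (hydroboration of a 4-aryloxystyrene) and ends directly at the hydroquinone level.
2. B–O–C ether: Chan–Lam–Evans coupling of a ring B phenol with 4-vinylphenylboronic acid at room temperature, so the vinyl group survives.
3. The ring B phenol is unmasked from an aldehyde by Baeyer–Villiger oxidation. The A–B bridge comes from hydroboration of 3-vinylanisole and B-alkyl Suzuki–Miyaura coupling with the ring B bromide, which gives the saturated bridge at once.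
4. No ring is built. The four benzene rings are bought and joined in the order A–B, then B–O–C, then C–D. The usual plan (Ullmann ether, two Wittig/hydrogenation bridges, protected ring D aldehyde) is not used, and the only protecting group (one benzyl) is bought in place.

Assumption: the SMILES holds no stereocentre, stereogenic double bond or axis, so the target is achiral and "single enantiomer" needs no stereocontrol.

**Step 1**
Reactants: 1 3-vinylanisole (1-ethenyl-3-methoxybenzene); 2 2-(benzyloxy)-5-bromobenzaldehyde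
Product: 4 2-(benzyloxy)-5-[2-(3-methoxyphenyl)ethyl]benzaldehyde, via B-alkyl-9-BBN 3 (not isolated)
Conditions: 1 (1.3 equiv), 9-BBN (1.25 equiv), THF, 0 °C to rt, 4 h; then 2 (1.0 equiv), PdCl2(dppf) (3 mol %), K3PO4 (3 M aq, 3 equiv), DMF, 50 °C, 12 h
Reagents that add atoms: 9-borabicyclo[3.3.1]nonane (9-BBN), B1C2CCCC1CCC2 (its cage stands in 3; only its hydrogen stays in 4)
Why: Anti-Markovnikov hydroboration of the styrene followed by B-alkyl Suzuki–Miyaura coupling (oxidative addition of the aryl bromide to zerovalent palladium, transfer of the primary alkyl group from the hydroxyborate, reductive elimination faster than beta-hydride loss on the dppf complex) gives the saturated A–B bridge in one flask, the slight excess of 1 leaves no B–H to reduce the aldehyde, and no stereocentre is formed.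

**Step 2**
Reactants: 4 2-(benzyloxy)-5-[2-(3-methoxyphenyl)ethyl]benzaldehyde
Product: 6 2-(benzyloxy)-5-[2-(3-methoxyphenyl)ethyl]phenol, via aryl formate 5 (not isolated)
Conditions: mCPBA (1.4 equiv), CH2Cl2, 0 °C to rt, 6 h; aq NaHCO3 wash; then K2CO3 (0.2 equiv), MeOH, rt, 30 min
Reagents that add atoms: mCPBA (3-chloroperoxybenzoic acid), O=C(OO)c1cccc(Cl)c1
Why: Baeyer–Villiger (Dakin-type) oxidation, in which the electron-rich aryl group with its ortho alkoxy donor migrates in preference to hydride, turns the formyl group into a formate that base-catalysed methanolysis cleaves to the phenol, nothing else in 4 is oxidised by a peracid at room temperature, and no stereocentre is formed.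

**Step 3**
Reactants: 6 2-(benzyloxy)-5-[2-(3-methoxyphenyl)ethyl]phenol; 7 (4-ethenylphenyl)boronic acid
Product: 8 1-(benzyloxy)-2-(4-ethenylphenoxy)-4-[2-(3-methoxyphenyl)ethyl]benzene
Conditions: 7 (2.0 equiv), Cu(OAc)2 (1.0 equiv, kept in the divalent state by air), pyridine (5 equiv), 4 Å MS, CH2Cl2, dry air, rt, 36 h
Reagents that add atoms: none
Why: Chan–Lam–Evans oxidative coupling (aryl transfer from boron to a copper phenoxide, oxidation to trivalent copper, C–O reductive elimination) makes the diaryl ether at room temperature, where the styrene neither polymerises nor enters Heck-type chemistry, the boronic acid carries no ortho substituent, and no stereocentre is formed.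

**Step 4**
Reactants: 8 1-(benzyloxy)-2-(4-ethenylphenoxy)-4-[2-(3-methoxyphenyl)ethyl]benzene; 9 1,4-benzoquinone
Product: 12 2-[2-(4-{2-(benzyloxy)-5-[2-(3-methoxyphenyl)ethyl]phenoxy}phenyl)ethyl]benzene-1,4-diol, via B-alkylcatecholborane 10 (not isolated), via O-boryl hydroquinone 11 (not isolated)
Conditions: catecholborane (2.0 equiv), Me2NC(O)Me (10 mol %), CH2Cl2, reflux, 4 h; MeOH (1.2 equiv), 0 °C, 15 min (destroys excess B–H); then 9 (1.5 equiv), DMPU (1 equiv), air inlet (trace O2 as initiator), 0 °C to rt, 3 h; pH 7 aqueous work-up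
Reagents that add atoms: catecholborane (1,3,2-benzodioxaborole), B1Oc2ccccc2O1 (its boron ring stands in 10 and 11; only its hydrogen stays in 12)
Why: Key step: amide-catalysed anti-Markovnikov hydroboration gives the primary B-alkylcatecholborane, and traces of O2 start a radical chain (organoborane reductive alkylation of a quinone, a radical conjugate addition) in which the 2-arylethyl radical adds to a ring carbon of 9 and the resulting oxygen-centred radical displaces the next alkyl radical from the boron of 10, so that tautomerisation and hydrolysis of 11 deliver the 2-alkylhydroquinone at the right oxidation level with no protecting group on ring D and no stereocentre formed.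

**Step 5**
Reactants: 12 2-[2-(4-{2-(benzyloxy)-5-[2-(3-methoxyphenyl)ethyl]phenoxy}phenyl)ethyl]benzene-1,4-diol
Product: 13 2-[2-(4-{2-hydroxy-5-[2-(3-methoxyphenyl)ethyl]phenoxy}phenyl)ethyl]benzene-1,4-diol (CNP0211397.0)
Conditions: H2 (1 atm), 10% Pd/C, EtOAc–MeOH, rt, 6 h; filtration under argon
Reagents that add atoms: none
Why: Catalytic hydrogenolysis cleaves the single benzylic C–O bond while the methyl ether, the diaryl ether and the arenes are inert, and the reducing medium also returns any ring D quinone formed by adventitious oxidation to the hydroquinone, so the achiral target is released with no stereocentre to set.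

**Compound list**
1 | 3-vinylanisole (1-ethenyl-3-methoxybenzene) | COc1cccc(C=C)c1 | starting material
2 | 2-(benzyloxy)-5-bromobenzaldehyde | O=Cc1cc(Br)ccc1OCc1ccccc1 | starting material
3 | 9-[2-(3-methoxyphenyl)ethyl]-9-borabicyclo[3.3.1]nonane | COc1cccc(CCB2C3CCCC2CCC3)c1 | intermediate (not isolated)
4 | 2-(benzyloxy)-5-[2-(3-methoxyphenyl)ethyl]benzaldehyde | COc1cccc(CCc2ccc(OCc3ccccc3)c(C=O)c2)c1 | intermediate
5 | 2-(benzyloxy)-5-[2-(3-methoxyphenyl)ethyl]phenyl formate | COc1cccc(CCc2ccc(OCc3ccccc3)c(OC=O)c2)c1 | intermediate (not isolated)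
6 | 2-(benzyloxy)-5-[2-(3-methoxyphenyl)ethyl]phenol | COc1cccc(CCc2ccc(OCc3ccccc3)c(O)c2)c1 | intermediate
7 | (4-ethenylphenyl)boronic acid | C=Cc1ccc(B(O)O)cc1 | starting material
8 | 1-(benzyloxy)-2-(4-ethenylphenoxy)-4-[2-(3-methoxyphenyl)ethyl]benzene | COc1cccc(CCc2ccc(OCc3ccccc3)c(Oc3ccc(C=C)cc3)c2)c1 | intermediate
9 | 1,4-benzoquinone | O=C1C=CC(=O)C=C1 | starting material
10 | 2-[2-(4-{2-(benzyloxy)-5-[2-(3-methoxyphenyl)ethyl]phenoxy}phenyl)ethyl]-1,3,2-benzodioxaborole | COc1cccc(CCc2ccc(OCc3ccccc3)c(Oc3ccc(CCB4Oc5ccccc5O4)cc3)c2)c1 | intermediate (not isolated)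
11 | 4-(1,3,2-benzodioxaborol-2-yloxy)-2-[2-(4-{2-(benzyloxy)-5-[2-(3-methoxyphenyl)ethyl]phenoxy}phenyl)ethyl]phenol | COc1cccc(CCc2ccc(OCc3ccccc3)c(Oc3ccc(CCc4cc(OB5Oc6ccccc6O5)ccc4O)cc3)c2)c1 | intermediate (not isolated)
12 | 2-[2-(4-{2-(benzyloxy)-5-[2-(3-methoxyphenyl)ethyl]phenoxy}phenyl)ethyl]benzene-1,4-diol | COc1cccc(CCc2ccc(OCc3ccccc3)c(Oc3ccc(CCc4cc(O)ccc4O)cc3)c2)c1 | intermediate
13 | 2-[2-(4-{2-hydroxy-5-[2-(3-methoxyphenyl)ethyl]phenoxy}phenyl)ethyl]benzene-1,4-diol | COc1cccc(CCc2ccc(O)c(Oc3ccc(CCc4cc(O)ccc4O)cc3)c2)c1 | target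

**Total step count:** 5. **Longest linear sequence:** 5 (2 → 4 → 6 → 8 → 12 → 13).

**Three steps most likely to fail**

**Step 4.**
- Risk: a primary alkyl radical is the hardest kind to release from a B-alkylcatecholborane.
- Risk: the minor Markovnikov boronate gives a benzylic radical and hence a branched isomer.
- Risk: attack at the quinone oxygen, or oxidation of 12 by excess 9, can cost yield.
- Fallback: it sets out from 8 and comes back at 13. Bromohydroquinone is benzylated (BnBr, K2CO3, DMF) to 1,4-bis(benzyloxy)-2-bromobenzene F1. Compound 8 is hydroborated with 9-BBN to the B-alkyl-9-BBN adduct F2. This is coupled with F1 (PdCl2(dppf), K3PO4, DMF–THF–H2O, 50 °C) to the tris(benzyl) ether F3. H2 over 10% Pd/C then removes all three benzyl groups and gives 13.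
- Change of approach: a two-electron cross-coupling with a preformed, protected ring D replaces the radical alkylation of a free quinone.

**Step 3.**
- Risk: the phenol is flanked by a benzyloxy group and is electron-rich, so arylation may be slow and oxidation by copper and air may compete.
- Risk: the boronic acid can protodeboronate or homocouple.
- Fallback: it sets out from 6 and comes back at 8. Nucleophilic aromatic substitution of the phenoxide of 6 on 4-fluorobenzaldehyde (K2CO3, DMF, 110 °C) gives 4-{2-(benzyloxy)-5-[2-(3-methoxyphenyl)ethyl]phenoxy}benzaldehyde F4. Wittig methylenation (Ph3PCH3Br, KOtBu, THF, 0 °C) converts it into 8.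
- Change of approach: the ether is made by addition–elimination on an activated fluoroarene, and the vinyl group is installed afterwards.

**Step 1.**
- Risk: the aldehyde may be reduced by residual B–H or by beta-hydride transfer from 3.
- Risk: beta-hydride elimination can return styrene.
- Fallback: it sets out from 2 and comes back at 6. Compound 2 is oxidised first (mCPBA, CH2Cl2; then K2CO3, MeOH) through 2-(benzyloxy)-5-bromophenyl formate F5 to 2-(benzyloxy)-5-bromophenol F6. Mizoroki–Heck coupling with 1 (Pd(OAc)2, P(o-tol)3, K2CO3, DMF, 100 °C) gives the (E)-stilbene 2-(benzyloxy)-5-[(E)-2-(3-methoxyphenyl)ethenyl]phenol F7. Diimide (TsNHNH2, NaOAc, THF–H2O, reflux) saturates the alkene without touching the benzyl ether and gives 6.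
- Change of approach: no borane ever meets the aldehyde, and the bridge is made as an alkene and then reduced.

**Further compounds**
F1 | step 4 | 1,4-bis(benzyloxy)-2-bromobenzene | Brc1cc(OCc2ccccc2)ccc1OCc1ccccc1
F2 | step 4 | 9-[2-(4-{2-(benzyloxy)-5-[2-(3-methoxyphenyl)ethyl]phenoxy}phenyl)ethyl]-9-borabicyclo[3.3.1]nonane | COc1cccc(CCc2ccc(OCc3ccccc3)c(Oc3ccc(CCB4C5CCCC4CCC5)cc3)c2)c1
F3 | step 4 | 1,4-bis(benzyloxy)-2-[2-(4-{2-(benzyloxy)-5-[2-(3-methoxyphenyl)ethyl]phenoxy}phenyl)ethyl]benzene | COc1cccc(CCc2ccc(OCc3ccccc3)c(Oc3ccc(CCc4cc(OCc5ccccc5)ccc4OCc6ccccc6)cc3)c2)c1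
F4 | step 3 | 4-{2-(benzyloxy)-5-[2-(3-methoxyphenyl)ethyl]phenoxy}benzaldehyde | COc1cccc(CCc2ccc(OCc3ccccc3)c(Oc3ccc(C=O)cc3)c2)c1
F5 | step 1 | 2-(benzyloxy)-5-bromophenyl formate | O=COc1cc(Br)ccc1OCc1ccccc1
F6 | step 1 | 2-(benzyloxy)-5-bromophenol | Oc1cc(Br)ccc1OCc1ccccc1
F7 | step 1 | 2-(benzyloxy)-5-[(E)-2-(3-methoxyphenyl)ethenyl]phenol | COc1cccc(/C=C/c2ccc(OCc3ccccc3)c(O)c2)c1
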